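The tricycle is opened at the cyclobutane bond C10–C11. In the cis-fused cyclohexenone/cycloheptane that results, carbonyl carbon C10 and methyl-bearing C11 lie three bonds apart on either side of the C5–C6 ring fusion, and C11 is flanked by oxygenated C1; an epoxide spanning C11 and C1 is therefore the radical source. In one operation Cp2TiCl opens it to the tertiary C11 radical, which adds across the ring to the C10 ketone, so that the four-membered ring, the C10 and C11 stereocentres and the free C1 hydroxyl arise together. The precursor, a cis-fused bicyclo[5.4.0] epoxy enone carrying the C3 isovalerate, is built from (R)-carvone by radical α′-alkylation, allylboration, kinetic C5 epimerisation, ring-closing metathesis and epoxidation.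

Key step: step 8

Locants: C1 carries the senecioate, C2 is the CH2 between the two carbinol carbons, C3 carries the isovalerate, C4 is the CMe2 carbon, C5/C6/C10/C11 form the cyclobutane (C11 quaternary with a methyl, C6 next to the ketone C7), and C8=C9 is the enone double bond with the methyl on C9.
Assumption: 2-bromo-2-methylpropanal (4) is taken as a purchased reagent.
Remark: the side chain is put on C5 through the enol silane of carvone because α′-halocarvones aromatise with amine bases; the ring fusion is set cis by kinetic protonation because the trans-fused isomer is expected to be the more stable one.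
Remark: the allylborane of step 3 is defined by its origin from (−)-α-pinene and by its SMILES, since sign conventions for these boranes vary.

Step 1
Reactants: 1 (R)-carvone
Product: 3 trimethyl{[(3R)-6-methyl-3-(prop-1-en-2-yl)cyclohexa-1,5-dien-1-yl]oxy}silane, via lithium dienolate 2 (not isolated)
Conditions: LiN(iPr)2, THF, −78 °C; Me3SiCl, −78 °C to rt
Reagents that add atoms: chlorotrimethylsilane, C[Si](C)(C)Cl
Why: Kinetic α′-deprotonation of the enone at the C5 methylene gives the cross-conjugated dienolate, which is O-silylated (enol silane formation) without touching the C6 stereocentre.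

Step 2
Reactants: 3 the silyl dienol ether; 4 2-bromo-2-methylpropanal
Product: 5 2-methyl-2-[(1R,6R)-3-methyl-2-oxo-6-(prop-1-en-2-yl)cyclohex-3-en-1-yl]propanal (C4 trans to the isopropenyl group)
Conditions: fac-Ir(ppy)3 (1 mol %), 2,6-lutidine, MeCN, blue LEDs, rt
Reagents that add atoms: none
Why: Photoredox radical α-alkylation of an enol silane: reductive C–Br cleavage gives the electrophilic tertiary α-formyl radical, which should add to the electron-rich C5 terminus of the silyloxydiene on the face away from the C6 isopropenyl group (C5 set trans), and oxidation/desilylation of the siloxyallyl radical returns the enone.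

Step 3
Reactants: 5 the trans keto aldehyde
Product: 7 (5R,6R)-6-[(3R)-3-hydroxy-2-methylhex-5-en-2-yl]-2-methyl-5-(prop-1-en-2-yl)cyclohex-2-en-1-one, via borinate ester 6 (not isolated)
Conditions: (Ipc)2B(allyl) from (−)-α-pinene, Et2O, −78 °C; then HOCH2CH2NH2, rt
Reagents that add atoms: B-allyldiisopinocampheylborane from (−)-α-pinene, C=CCB([C@H]1C[C@H]2C[C@@H]([C@@H]1C)C2(C)C)[C@H]1C[C@H]2C[C@@H]([C@@H]1C)C2(C)C
Why: Brown allylboration through a chair Zimmerman–Traxler transition state: this enantiomer of the reagent should add to the Re face of the α-quaternary aldehyde and give the (R)-carbinol at C3, the enone ketone is inert at −78 °C, and the amine work-up avoids alkaline peroxide, which would epoxidise the enone.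

Step 4
Reactants: 7 the homoallylic alcohol
Product: 8 (3R)-2-methyl-2-[(1R,6R)-3-methyl-2-oxo-6-(prop-1-en-2-yl)cyclohex-3-en-1-yl]hex-5-en-3-yl 3-methylbutanoate
Conditions: (CH3)2CHCH2COCl, pyridine, DMAP (cat.), CH2Cl2, 0 °C to rt
Reagents that add atoms: 3-methylbutanoyl chloride, CC(C)CC(=O)Cl
Why: DMAP-catalysed acylation of the secondary C3 alcohol installs the isovalerate that the target keeps; no stereocentre is touched.

Step 5
Reactants: 8 the trans keto ester
Product: 10 (3R)-2-methyl-2-[(1S,6R)-3-methyl-2-oxo-6-(prop-1-en-2-yl)cyclohex-3-en-1-yl]hex-5-en-3-yl 3-methylbutanoate (C4 cis to the isopropenyl group), via dilithium bis-enolate 9 (not isolated)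
Conditions: LiN(iPr)2 (2.5 equiv), THF, −78 °C; inverse quench into AcOH/THF, −78 °C
Reagents that add atoms: none
Why: Deprotonation–kinetic protonation: in the cross-conjugated dienolate, A(1,2) strain with the quaternary C4 group on C5 should force the C6 isopropenyl group pseudoaxial, so the proton enters C5 from the opposite face and C4 ends cis to C11; the ester enolate formed by the excess base is simply reprotonated.

Step 6
Reactants: 10 the cis keto ester
Product: 11 cis-fused bicyclo[5.4.0] dienone (C11=C1 cycloheptene, C3 isovalerate, C4 gem-dimethyl, H5 and H6 cis, C8=C9(Me)–C10=O)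
Conditions: second-generation Grubbs catalyst (5 mol %), CH2Cl2 (0.005 M), 40 °C
Reagents that add atoms: none
Why: Ring-closing metathesis of the allyl terminus with the isopropenyl group should close the trisubstituted cycloheptene (gem-dimethyl effect, enone alkene inert), and the neutral conditions leave the kinetically set C5 centre alone.

Step 7
Reactants: 11 the cis-fused dienone
Product: 12 cis-fused C11–C1 epoxy enone (epoxide on the face of H5 and H6)
Conditions: mCPBA, NaHCO3, CH2Cl2, 0 °C
Reagents that add atoms: 3-chloroperoxybenzoic acid, OOC(=O)c1cccc(Cl)c1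
Why: Prilezhaev epoxidation is chemoselective for the electron-rich trisubstituted C11=C1 alkene over the enone, and attack on the convex face of the cis-fused bicycle (away from the six-membered ring and the C3 ester) should set C11 and C1.

Step 8
Reactants: 12 the epoxy enone
Product: 14 tricyclic diol (C1 secondary OH, C10 bridgehead OH, C3 isovalerate, C8=C9), via titanium dialkoxide 13 (not isolated)
Conditions: Cp2TiCl2 (2.5 equiv), Zn dust, THF, rt, slow addition of the Cp2TiCl solution to 12; 1 M HCl work-up
Reagents that add atoms: none
Why: Cp2TiCl (trivalent titanium) transfers one electron to the epoxide and cleaves the C11–O bond, giving the tertiary C11 radical with C1 held as a titanium alkoxide; the radical attacks the titanium-coordinated C10 carbonyl carbon and a second Cp2TiCl reduces the alkoxy radical, which makes the closure irreversible and leads to 13. The closest known reaction type is the reductive epoxide opening/4-exo radical addition to the enone carbonyl that turns carvone-derived epoxides into pinene-type cyclobutanols. The one new ring, cyclobutane C5–C6–C11–C10, closes in a transannular 4-exo-trig mode across the C5–C6 fusion bond. C10 and C11 are set by the framework: in the cis-fused bicycle C11 sits axial on the cyclohexenone and can reach C10 only on the face that C4 occupies at C5, so the bridging seven-membered ring fixes both centres, while C1 keeps the epoxide configuration because its C–O bond is never broken. The step needs ring closure to outrun capture of the radical by titanium (slow addition keeps Cp2TiCl dilute) and 1,2-attack at C10 to outrun conjugate attack at C8, which coordination of titanium to the carbonyl oxygen should secure as in the carvone cases.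

Step 9
Reactants: 14 the tricyclic diol
Product: 15 C1 senecioate with free C10 bridgehead alcohol
Conditions: (CH3)2C=CHCOCl (1.2 equiv), pyridine, DMAP (cat.), CH2Cl2, 0 °C
Reagents that add atoms: 3-methylbut-2-enoyl chloride, CC(C)=CC(=O)Cl
Why: Acylation should discriminate the secondary C1 alcohol from the tertiary bridgehead C10 alcohol, and pyridine instead of a trialkylamine limits vinylketene formation and deconjugation of the senecioyl group.

Step 10
Reactants: 15 the hydroxy diester
Product: 16 C10 methyl oxalate
Conditions: ClCOCO2Me, DMAP, pyridine, CH2Cl2, rt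
Reagents that add atoms: methyl chlorooxoacetate, COC(=O)C(=O)Cl
Why: DMAP-promoted acylation with the highly reactive oxalyl chloride half-ester converts the tertiary alcohol into a radical leaving group; the bridgehead position cannot eliminate.

Step 11
Reactants: 16 the methyl oxalate
Product: 17 C10-deoxy diester (longipin-2-ene 7,9-diester skeleton, C7 still CH2)
Conditions: Bu3SnH, AIBN, toluene, 110 °C
Reagents that add atoms: none
Why: Barton–McCombie-type deoxygenation through the tertiary methyl oxalate (Dolan–MacMillan variant): the stannyl radical adds to the oxalate, C10–O scission gives the bridgehead radical, whose orbital is orthogonal to C8=C9 (no allylic shift), and hydrogen transfer from the stannane can only give the bridgehead C10–H of the target.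

Step 12
Reactants: 17 the deoxy diester
Product: 18 target CNP0335239.1
Conditions: Rh2(cap)4 (1 mol %), t-BuOOH (5 equiv), K2CO3, CH2Cl2, rt
Reagents that add atoms: tert-butyl hydroperoxide, CC(C)(C)OO
Why: Allylic C–H oxidation of the ring methylene C7 to the enone, the α-pinene-to-verbenone transformation on the same bicyclo[3.1.1]heptene unit; the bridgehead allylic hydrogen is stereoelectronically inert and the ester alkene is electron-poor.

Compound list
1 | (R)-carvone, (5R)-2-methyl-5-(prop-1-en-2-yl)cyclohex-2-en-1-one | CC(=C)[C@@H]1CC=C(C)C(=O)C1 | starting material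
2 | lithium cross-conjugated dienolate of 1 | CC1=CC[C@@H](C(C)=C)C=C1[O-].[Li+] | intermediate
3 | trimethyl{[(3R)-6-methyl-3-(prop-1-en-2-yl)cyclohexa-1,5-dien-1-yl]oxy}silane | CC1=CC[C@@H](C(C)=C)C=C1O[Si](C)(C)C | intermediate
4 | 2-bromo-2-methylpropanal | CC(C)(Br)C=O | starting material
5 | 2-methyl-2-[(1R,6R)-3-methyl-2-oxo-6-(prop-1-en-2-yl)cyclohex-3-en-1-yl]propanal | O=CC(C)(C)[C@H]1[C@H](C(C)=C)CC=C(C)C1=O | intermediate
6 | diisopinocampheylborinate ester of 7 | C=CC[C@@H](OB([C@H]2C[C@H]3C[C@@H]([C@@H]2C)C3(C)C)[C@H]4C[C@H]5C[C@@H]([C@@H]4C)C5(C)C)C(C)(C)[C@H]1[C@H](C(C)=C)CC=C(C)C1=O | intermediate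
7 | (5R,6R)-6-[(3R)-3-hydroxy-2-methylhex-5-en-2-yl]-2-methyl-5-(prop-1-en-2-yl)cyclohex-2-en-1-one | C=CC[C@@H](O)C(C)(C)[C@H]1[C@H](C(C)=C)CC=C(C)C1=O | intermediate
8 | (3R)-2-methyl-2-[(1R,6R)-3-methyl-2-oxo-6-(prop-1-en-2-yl)cyclohex-3-en-1-yl]hex-5-en-3-yl 3-methylbutanoate | C=CC[C@@H](OC(=O)CC(C)C)C(C)(C)[C@H]1[C@H](C(C)=C)CC=C(C)C1=O | intermediate
9 | dilithium bis-enolate of 8 (ketone dienolate and ester enolate) | C=CC[C@@H](OC([O-])=CC(C)C)C(C)(C)C1=C([O-])C(C)=CC[C@H]1C(C)=C.[Li+].[Li+] | intermediate
10 | (3R)-2-methyl-2-[(1S,6R)-3-methyl-2-oxo-6-(prop-1-en-2-yl)cyclohex-3-en-1-yl]hex-5-en-3-yl 3-methylbutanoate | C=CC[C@@H](OC(=O)CC(C)C)C(C)(C)[C@@H]1[C@H](C(C)=C)CC=C(C)C1=O | intermediate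
11 | cis-fused bicyclo[5.4.0] dienone with C11=C1 alkene and C3 isovalerate | CC1=CC[C@@H](OC(=O)CC(C)C)C(C)(C)[C@@H]2[C@H]1CC=C(C)C2=O | intermediate
12 | cis-fused C11–C1 epoxy enone with C3 isovalerate | C[C@@]12O[C@@H]1C[C@@H](OC(=O)CC(C)C)C(C)(C)[C@@H]1[C@H]2CC=C(C)C1=O | intermediate
13 | bis(chlorotitanocene) dialkoxide of 14 (tetravalent titanium) | [O-][C@@H]1C[C@@H](OC(=O)CC(C)C)C(C)(C)[C@@H]2[C@H]3CC=C(C)[C@]2([O-])[C@]31C.[Ti+4].[Ti+4].[Cl-].[Cl-].c1cc[cH-]c1.c1cc[cH-]c1.c1cc[cH-]c1.c1cc[cH-]c1 | intermediate
14 | tricyclic diol: C10 bridgehead cyclobutanol, free C1 hydroxyl, C3 isovalerate | O[C@@H]1C[C@@H](OC(=O)CC(C)C)C(C)(C)[C@@H]2[C@H]3CC=C(C)[C@]2(O)[C@]31C | intermediate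
15 | C1 senecioate, C3 isovalerate, C10 tertiary alcohol | CC(C)=CC(=O)O[C@@H]1C[C@@H](OC(=O)CC(C)C)C(C)(C)[C@@H]2[C@H]3CC=C(C)[C@]2(O)[C@]31C | intermediate
16 | C10 methyl oxalate of 15 | CC(C)=CC(=O)O[C@@H]1C[C@@H](OC(=O)CC(C)C)C(C)(C)[C@@H]2[C@H]3CC=C(C)[C@]2(OC(=O)C(=O)OC)[C@]31C | intermediate
17 | C10-deoxy diester (C7 methylene, C8=C9) | CC(C)=CC(=O)O[C@@H]1C[C@@H](OC(=O)CC(C)C)C(C)(C)[C@@H]2[C@H]3CC=C(C)[C@@H]2[C@]31C | intermediate
18 | CNP0335239.1, longipin-2-en-1-one 7,9-diester (C3 isovalerate, C1 senecioate) | CC(C)=CC(=O)O[C@@H]1C[C@@H](OC(=O)CC(C)C)C(C)(C)[C@@H]2[C@H]3C(=O)C=C(C)[C@@H]2[C@]31C | target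

Total step count: 12. Longest linear sequence: 12 steps from (R)-carvone.

Steps most likely to fail

1. Step 8. The tertiary C11 radical may be captured by a second titanium (β-hydride elimination or reduction) before the strained ring closes, the enone may be reduced, or the radical may add in the conjugate sense at C8. Fallback, setting out from 12 and returning at 14: the epoxide is isomerised on purpose with Cp2TiCl in excess, added in one portion in THF, to the exocyclic allylic alcohol F1 (C11=CH2, C1–OH). The same C11 radical is then regenerated from this 1,1-disubstituted alkene by iron-hydride hydrogen-atom transfer (Fe(acac)3, PhSiH3, EtOH, 60 °C). No stoichiometric low-valent metal is present to intercept it, so it should close on the C10 ketone as in hydrogen-atom-transfer-initiated alkene–ketone cyclisations and give 14.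

2. Step 5. Deprotonation may occur at the γ-methylene C7 instead of the hindered C5–H, or the proton may be delivered with poor facial selectivity or after equilibration during the quench. Fallback, setting out from 8 and returning at 10: soft enolisation with t-BuMe2SiOTf/Et3N (CH2Cl2, 0 °C), which leaves the ester untouched, gives the isolable silyl dienol ether F2. Protodesilylation with HF·pyridine (THF, −40 °C) then delivers the proton under non-equilibrating acidic conditions, again anti to the pseudoaxial isopropenyl group.

3. Step 2. Addition of the tertiary radical to the hindered C5 terminus may be slow, so that addition to the isopropenyl group or hydrolysis of the enol silane takes over. Fallback, setting out from 3 and returning at 5: SnCl4-promoted Mukaiyama–Michael addition of 3 to 2-methyl-1-nitroprop-1-ene (CH2Cl2, −78 °C) forms the same C4–C5 bond and gives the γ-nitro ketone F3. A reductive Nef reaction (NaOMe, MeOH, −40 °C, then buffered aqueous TiCl3) unveils the aldehyde, the nitronate being kept cold to prevent its addition to the enone.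

Further compounds
F1 | step 8 | exocyclic allylic alcohol (C11=CH2, C1–OH, cis-fused enone, C3 isovalerate) | C=C1[C@H](O)C[C@@H](OC(=O)CC(C)C)C(C)(C)[C@@H]2[C@H]1CC=C(C)C2=O
F2 | step 5 | tert-butyldimethylsilyl dienol ether of 8 (C5=C10–OSi) | C=CC[C@@H](OC(=O)CC(C)C)C(C)(C)C1=C(O[Si](C)(C)C(C)(C)C)C(C)=CC[C@H]1C(C)=C
F3 | step 2 | trans γ-nitro ketone, (5R,6R)-2-methyl-6-(2-methyl-1-nitropropan-2-yl)-5-(prop-1-en-2-yl)cyclohex-2-en-1-one | O=[N+]([O-])CC(C)(C)[C@H]1[C@H](C(C)=C)CC=C(C)C1=O
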